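**Retrosynthetic overview**

1. Miyabenol A ⇐ global desilylation ⇐ Heck installation of the 4‑oxystyryl group on the C4–Br of ring A in the tris(dihydrobenzofuran) 25.
2. Each trans‑2,3‑diaryl‑2,3‑dihydrobenzofuran (DHB) ⇐ 2‑hydroxy‑DHB lactol + ArMgBr, then acid‑mediated O‑cyclisation, which sets C2 trans to C3.
3. Each lactol ⇐ ozonolysis of an o‑(1‑arylbut‑2‑enyl)phenol ⇐ aromatic Claisen [3,3] rearrangement of an aryl (E)‑1‑methyl‑3‑arylallyl ether. This forms the C3–C3a bond and sets C3 by 1,3‑chirality transfer from the carbinol centre of 3‑butyn‑2‑ol.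
4. Each ether ⇐ Mitsunobu of phenol 3 with an (E)‑4‑arylbut‑3‑en‑2‑ol ⇐ Sonogashira/Red‑Al on the C4–Br of the previous ring.
5. Ring order: C ((S)‑butynol) → B ((R)‑butynol) → A ((S)‑butynol), then the styryl group.

Assumption: (S)‑ and (R)‑3‑butyn‑2‑ol, (4‑bromophenoxy)triisopropylsilane and 4‑(TBSO)styrene are purchased. The target SMILES is read as rings A and C (2R,3R)‑trans and ring B (2S,3S)‑trans.

Abbreviations: TIPSO = (triisopropylsilyl)oxy; TBSO = (tert‑butyldimethylsilyl)oxy.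
"C‑unit" = (2R,3R)‑3‑[3,5‑bis(TIPSO)phenyl]‑6‑(TIPSO)‑2‑[4‑(TIPSO)phenyl]‑2,3‑dihydrobenzofuran‑4‑yl.
"BC‑unit" = (2S,3S)‑3‑(C‑unit)‑6‑(TIPSO)‑2‑[4‑(TIPSO)phenyl]‑2,3‑dihydrobenzofuran‑4‑yl.

---

**Step 1**
Reactants: 1, 5‑bromoresorcinol; 2, TIPSCl
Product: 3, 3‑bromo‑5‑(TIPSO)phenol, and 4, 1‑bromo‑3,5‑bis(TIPSO)benzene (both isolated and both used)
Conditions: TIPSCl (1.4 equiv), imidazole, DMF, 0 °C → rt; chromatography, recovered 1 recycled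
Reagents that add atoms: TIPSCl, Cl[Si](C(C)C)(C(C)C)C(C)C
Why: Statistical O‑silylation of a symmetric diphenol gives the mono‑ether (phenol partner for all three rings) and the bis‑ether (terminal resorcinol ring) in one operation.

**Ring C**

**Step 2**
Reactants: 4; 5, (S)‑3‑butyn‑2‑ol
Product: 6, (S)‑4‑[3,5‑bis(TIPSO)phenyl]but‑3‑yn‑2‑ol
Conditions: Pd(PhCN)2Cl2, P(t‑Bu)3·HBF4, CuI, i‑Pr2NH, dioxane, rt → 45 °C
Reagents that add atoms: 5 (reactant), C[C@H](O)C#C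
Why: Sonogashira coupling under amine conditions that tolerate aryl silyl ethers; the purchased carbinol stereocentre is untouched.

**Step 3**
Reactants: 6
Product: 7, (S,E)‑4‑[3,5‑bis(TIPSO)phenyl]but‑3‑en‑2‑ol
Conditions: Red‑Al, THF, 0 °C → rt; Rochelle salt
Reagents that add atoms: none
Why: Hydroxyl‑directed trans‑hydroalumination of the propargylic alcohol gives only the E‑allylic alcohol.

**Step 4**
Reactants: 7; 3
Product: 8, 1‑bromo‑3‑{[(2R,3E)‑4‑(3,5‑bis(TIPSO)phenyl)but‑3‑en‑2‑yl]oxy}‑5‑(TIPSO)benzene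
Conditions: PPh3, DIAD, toluene, −10 → 0 °C
Reagents that add atoms: 3 (reactant), Oc1cc(Br)cc(O[Si](C(C)C)(C(C)C)C(C)C)c1
Why: Mitsunobu etherification proceeds by SN2 inversion, (S)‑alcohol → (R)‑ether; SN2′ is disfavoured because it would break styrene conjugation.

**Step 5**
Reactants: 8
Product: 9, 3‑bromo‑2‑[(1R,2E)‑1‑(3,5‑bis(TIPSO)phenyl)but‑2‑en‑1‑yl]‑5‑(TIPSO)phenol
Conditions: PhNEt2 (degassed), 180 °C, sealed tube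
Reagents that add atoms: none
Why: Aromatic Claisen [3,3] rearrangement through a chair TS with CH3 pseudo‑equatorial; C–O cleavage and C–C formation occur on the same allyl face, so the (R)‑carbinol centre is relayed to the (R)‑diarylmethine (future C3). The meta‑Br (directs toward itself) and the bulky OTIPS (directs to its para position) both favour the ortho carbon between O and Br. The minor Z/regio‑isomers are removed by chromatography.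

**Step 6**
Reactants: 9
Product: 10, (3R)‑4‑bromo‑3‑[3,5‑bis(TIPSO)phenyl]‑6‑(TIPSO)‑2,3‑dihydrobenzofuran‑2‑ol (anomeric mixture)
Conditions: O3, CH2Cl2/MeOH, −78 °C (Sudan III end point); Me2S, −78 °C → rt
Reagents that add atoms: ozone, [O-][O+]=O
Why: Ozonolysis of the propenyl group (acetaldehyde lost); the α,α‑diaryl aldehyde is trapped by the ortho‑phenol as a lactol, which protects C3 from enolisation.

**Step 7**
Reactants: 10; 11, (4‑bromophenoxy)triisopropylsilane (as its Grignard reagent)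
Product: 12, (2R,3R)‑4‑bromo‑3‑[3,5‑bis(TIPSO)phenyl]‑6‑(TIPSO)‑2‑[4‑(TIPSO)phenyl]‑2,3‑dihydrobenzofuran (2,3‑trans)
Conditions: 4‑TIPSOC6H4MgBr (from 11, Mg, THF; 3.5 equiv), LaCl3·2LiCl, THF, −40 → 0 °C; then CH2Cl2, TFA, 0 °C (one pot, diol not isolated)
Reagents that add atoms: [4‑(TIPSO)phenyl]magnesium bromide, Br[Mg]c1ccc(O[Si](C(C)C)(C(C)C)C(C)C)cc1
Why: Grignard addition to the open‑chain aldehyde, then acid ionises the p‑silyloxybenzylic alcohol to a quinone‑methide‑type cation. The phenol closes the five‑membered ring anti to the C3 aryl group, and the closure is reversible, so it converges on trans and C2 (R) is controlled by C3.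

**Ring B**

**Step 8**
Reactants: 12; 13, (R)‑3‑butyn‑2‑ol
Product: 14, (R)‑4‑(C‑unit)but‑3‑yn‑2‑ol
Conditions: Pd(PhCN)2Cl2, P(t‑Bu)3·HBF4, CuI, i‑Pr2NH, dioxane, 50 °C
Reagents that add atoms: 13 (reactant), C[C@@H](O)C#C
Why: Sonogashira coupling; the bulky electron‑rich phosphine handles the mono‑ortho‑substituted aryl bromide.

**Step 9**
Reactants: 14
Product: 15, (R,E)‑4‑(C‑unit)but‑3‑en‑2‑ol
Conditions: Red‑Al, THF, 0 °C → rt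
Reagents that add atoms: none
Why: Directed trans‑hydroalumination gives the E‑alkene; aryl TIPS ethers and the DHB ring are inert.

**Step 10**
Reactants: 15; 3
Product: 16, 1‑bromo‑3‑{[(2S,3E)‑4‑(C‑unit)but‑3‑en‑2‑yl]oxy}‑5‑(TIPSO)benzene
Conditions: PPh3, DIAD, toluene, −10 → 0 °C
Reagents that add atoms: 3 (reactant), Oc1cc(Br)cc(O[Si](C(C)C)(C(C)C)C(C)C)c1
Why: Mitsunobu inversion, (R)‑alcohol → (S)‑ether.

**Step 11**
Reactants: 16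
Product: 17, 3‑bromo‑2‑[(1S,2E)‑1‑(C‑unit)but‑2‑en‑1‑yl]‑5‑(TIPSO)phenol
Conditions: PhNEt2, 180 °C, sealed tube
Reagents that add atoms: none
Why: Aromatic Claisen [3,3] rearrangement with 1,3‑chirality transfer as in step 5; the enantiomeric carbinol gives the opposite (S) configuration required for ring B. The minor diastereomer is separable because ring C is already present.

**Step 12**
Reactants: 17
Product: 18, (3S)‑4‑bromo‑3‑(C‑unit)‑6‑(TIPSO)‑2,3‑dihydrobenzofuran‑2‑ol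
Conditions: O3, CH2Cl2/MeOH, −78 °C (Sudan III); Me2S
Reagents that add atoms: ozone, [O-][O+]=O
Why: Chemoselective alkene ozonolysis (arenes are much slower at −78 °C with indicator control), with lactol trapping.

**Step 13**
Reactants: 18; 11 (as Grignard)
Product: 19, (2S,3S)‑4‑bromo‑3‑(C‑unit)‑6‑(TIPSO)‑2‑[4‑(TIPSO)phenyl]‑2,3‑dihydrobenzofuran
Conditions: 4‑TIPSOC6H4MgBr, LaCl3·2LiCl, THF, −40 → 0 °C; then CH2Cl2, TFA, 0 °C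
Reagents that add atoms: Br[Mg]c1ccc(O[Si](C(C)C)(C(C)C)C(C)C)cc1
Why: Aryl addition then cation‑mediated trans‑selective O‑cyclisation as in step 7. Ring C can only reopen at C2–O and recloses trans, because its C3 is fixed.

**Ring A**

**Step 14**
Reactants: 19; 5, (S)‑3‑butyn‑2‑ol
Product: 20, (S)‑4‑(BC‑unit)but‑3‑yn‑2‑ol
Conditions: Pd(PhCN)2Cl2, P(t‑Bu)3·HBF4, CuI, i‑Pr2NH, dioxane, 50 °C
Reagents that add atoms: 5 (reactant), C[C@H](O)C#C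
Why: Sonogashira coupling as in step 8.

**Step 15**
Reactants: 20
Product: 21, (S,E)‑4‑(BC‑unit)but‑3‑en‑2‑ol
Conditions: Red‑Al, THF, 0 °C → rt
Reagents that add atoms: none
Why: Directed trans‑hydroalumination gives the E‑allylic alcohol.

**Step 16**
Reactants: 21; 3
Product: 22, 1‑bromo‑3‑{[(2R,3E)‑4‑(BC‑unit)but‑3‑en‑2‑yl]oxy}‑5‑(TIPSO)benzene
Conditions: PPh3, DIAD, toluene, −10 → 0 °C
Reagents that add atoms: 3 (reactant), Oc1cc(Br)cc(O[Si](C(C)C)(C(C)C)C(C)C)c1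
Why: Mitsunobu inversion, (S)‑alcohol → (R)‑ether.

**Step 17**
Reactants: 22
Product: 23, 3‑bromo‑2‑[(1R,2E)‑1‑(BC‑unit)but‑2‑en‑1‑yl]‑5‑(TIPSO)phenol
Conditions: PhNEt2, 180 °C, sealed tube
Reagents that add atoms: none
Why: Aromatic Claisen [3,3] rearrangement; the (R)‑ether gives the (R)‑diarylmethine of ring A by chair‑TS chirality transfer.

**Step 18**
Reactants: 23
Product: 24, (3R)‑4‑bromo‑3‑(BC‑unit)‑6‑(TIPSO)‑2,3‑dihydrobenzofuran‑2‑ol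
Conditions: O3, CH2Cl2/MeOH, −78 °C (Sudan III); Me2S
Reagents that add atoms: ozone, [O-][O+]=O
Why: Ozonolysis with lactol trapping as before.

**Step 19**
Reactants: 24; 11 (as Grignard)
Product: 25, (2R,3R)‑4‑bromo‑3‑(BC‑unit)‑6‑(TIPSO)‑2‑[4‑(TIPSO)phenyl]‑2,3‑dihydrobenzofuran
Conditions: 4‑TIPSOC6H4MgBr, LaCl3·2LiCl, THF, −40 → 0 °C; then CH2Cl2, TFA, 0 °C
Reagents that add atoms: Br[Mg]c1ccc(O[Si](C(C)C)(C(C)C)C(C)C)cc1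
Why: Grignard addition then trans‑selective cationic O‑cyclisation; C2 of ring A is set trans to C3.

**End game**

**Step 20**
Reactants: 25; 26, tert‑butyldimethyl(4‑vinylphenoxy)silane
Product: 27, (2R,3R)‑3‑(BC‑unit)‑4‑[(E)‑4‑(TBSO)styryl]‑6‑(TIPSO)‑2‑[4‑(TIPSO)phenyl]‑2,3‑dihydrobenzofuran (nona‑silyl miyabenol A)
Conditions: Pd2(dba)3, P(t‑Bu)3·HBF4, Cy2NMe, dioxane, 90 °C
Reagents that add atoms: 26 (reactant), C=Cc1ccc(O[Si](C)(C)C(C)(C)C)cc1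
Why: Mizoroki–Heck reaction of the hindered aryl bromide with a styrene gives the E‑stilbene via syn‑insertion/syn‑β‑hydride elimination; no stereocentre is involved.

**Step 21**
Reactants: 27
Product: 28, miyabenol A
Conditions: TBAF/AcOH (1:1, excess), THF, 0 °C → rt, dark, Ar
Reagents that add atoms: none
Why: Fluoride cleaves all nine aryl silyl ethers; the AcOH buffer keeps the phenols protonated, avoiding quinone‑methide ring opening of the 2‑(4‑hydroxyphenyl)‑DHB units.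

---

**Compound list**

1 | 5‑bromoresorcinol | Oc1cc(O)cc(Br)c1 | starting material
2 | triisopropylsilyl chloride | Cl[Si](C(C)C)(C(C)C)C(C)C | starting material
3 | 3‑bromo‑5‑(TIPSO)phenol | Oc1cc(Br)cc(O[Si](C(C)C)(C(C)C)C(C)C)c1 | intermediate
4 | 1‑bromo‑3,5‑bis(TIPSO)benzene | Brc1cc(O[Si](C(C)C)(C(C)C)C(C)C)cc(O[Si](C(C)C)(C(C)C)C(C)C)c1 | intermediate
5 | (S)‑3‑butyn‑2‑ol | C[C@H](O)C#C | starting material
6 | (S)‑4‑[3,5‑bis(TIPSO)phenyl]but‑3‑yn‑2‑ol | C[C@H](O)C#Cc1cc(O[Si](C(C)C)(C(C)C)C(C)C)cc(O[Si](C(C)C)(C(C)C)C(C)C)c1 | intermediate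
7 | (S,E)‑4‑[3,5‑bis(TIPSO)phenyl]but‑3‑en‑2‑ol | C[C@H](O)/C=C/c1cc(O[Si](C(C)C)(C(C)C)C(C)C)cc(O[Si](C(C)C)(C(C)C)C(C)C)c1 | intermediate
8 | (R,E)‑aryl allyl ether (ring C) | C[C@@H](Oc1cc(Br)cc(O[Si](C(C)C)(C(C)C)C(C)C)c1)/C=C/c1cc(O[Si](C(C)C)(C(C)C)C(C)C)cc(O[Si](C(C)C)(C(C)C)C(C)C)c1 | intermediate
9 | 3‑bromo‑2‑[(1R,2E)‑1‑(3,5‑bis(TIPSO)phenyl)but‑2‑enyl]‑5‑(TIPSO)phenol | Brc1cc(O[Si](C(C)C)(C(C)C)C(C)C)cc(O)c1[C@@H](c1cc(O[Si](C(C)C)(C(C)C)C(C)C)cc(O[Si](C(C)C)(C(C)C)C(C)C)c1)/C=C/C | intermediate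
10 | (3R)‑lactol, ring C | Brc1cc(O[Si](C(C)C)(C(C)C)C(C)C)cc2c1[C@@H](c1cc(O[Si](C(C)C)(C(C)C)C(C)C)cc(O[Si](C(C)C)(C(C)C)C(C)C)c1)C(O)O2 | intermediate
11 | (4‑bromophenoxy)triisopropylsilane | Brc1ccc(O[Si](C(C)C)(C(C)C)C(C)C)cc1 | starting material
12 | (2R,3R)‑ring‑C bromide | Brc1cc(O[Si](C(C)C)(C(C)C)C(C)C)cc2c1[C@@H](c1cc(O[Si](C(C)C)(C(C)C)C(C)C)cc(O[Si](C(C)C)(C(C)C)C(C)C)c1)[C@H](c1ccc(O[Si](C(C)C)(C(C)C)C(C)C)cc1)O2 | intermediate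
13 | (R)‑3‑butyn‑2‑ol | C[C@@H](O)C#C | starting material
14 | (R)‑4‑(C‑unit)but‑3‑yn‑2‑ol | C[C@@H](O)C#Cc1cc(O[Si](C(C)C)(C(C)C)C(C)C)cc2c1[C@@H](c1cc(O[Si](C(C)C)(C(C)C)C(C)C)cc(O[Si](C(C)C)(C(C)C)C(C)C)c1)[C@H](c1ccc(O[Si](C(C)C)(C(C)C)C(C)C)cc1)O2 | intermediate
15 | (R,E)‑4‑(C‑unit)but‑3‑en‑2‑ol | C[C@@H](O)/C=C/c1cc(O[Si](C(C)C)(C(C)C)C(C)C)cc2c1[C@@H](c1cc(O[Si](C(C)C)(C(C)C)C(C)C)cc(O[Si](C(C)C)(C(C)C)C(C)C)c1)[C@H](c1ccc(O[Si](C(C)C)(C(C)C)C(C)C)cc1)O2 | intermediate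
16 | (S,E)‑aryl allyl ether (ring B) | C[C@H](Oc1cc(Br)cc(O[Si](C(C)C)(C(C)C)C(C)C)c1)/C=C/c1cc(O[Si](C(C)C)(C(C)C)C(C)C)cc2c1[C@@H](c1cc(O[Si](C(C)C)(C(C)C)C(C)C)cc(O[Si](C(C)C)(C(C)C)C(C)C)c1)[C@H](c1ccc(O[Si](C(C)C)(C(C)C)C(C)C)cc1)O2 | intermediate
17 | 3‑bromo‑2‑[(1S,2E)‑1‑(C‑unit)but‑2‑enyl]‑5‑(TIPSO)phenol | Brc3cc(O[Si](C(C)C)(C(C)C)C(C)C)cc(O)c3[C@H](c1cc(O[Si](C(C)C)(C(C)C)C(C)C)cc2c1[C@@H](c1cc(O[Si](C(C)C)(C(C)C)C(C)C)cc(O[Si](C(C)C)(C(C)C)C(C)C)c1)[C@H](c1ccc(O[Si](C(C)C)(C(C)C)C(C)C)cc1)O2)/C=C/C | intermediate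
18 | (3S)‑lactol, ring B | Brc3cc(O[Si](C(C)C)(C(C)C)C(C)C)cc4c3[C@H](c1cc(O[Si](C(C)C)(C(C)C)C(C)C)cc2c1[C@@H](c1cc(O[Si](C(C)C)(C(C)C)C(C)C)cc(O[Si](C(C)C)(C(C)C)C(C)C)c1)[C@H](c1ccc(O[Si](C(C)C)(C(C)C)C(C)C)cc1)O2)C(O)O4 | intermediate
19 | B–C bromide (B: 2S,3S; C: 2R,3R) | Brc3cc(O[Si](C(C)C)(C(C)C)C(C)C)cc4c3[C@H](c1cc(O[Si](C(C)C)(C(C)C)C(C)C)cc2c1[C@@H](c1cc(O[Si](C(C)C)(C(C)C)C(C)C)cc(O[Si](C(C)C)(C(C)C)C(C)C)c1)[C@H](c1ccc(O[Si](C(C)C)(C(C)C)C(C)C)cc1)O2)[C@@H](c1ccc(O[Si](C(C)C)(C(C)C)C(C)C)cc1)O4 | intermediate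
20 | (S)‑4‑(BC‑unit)but‑3‑yn‑2‑ol | C[C@H](O)C#Cc3cc(O[Si](C(C)C)(C(C)C)C(C)C)cc4c3[C@H](c1cc(O[Si](C(C)C)(C(C)C)C(C)C)cc2c1[C@@H](c1cc(O[Si](C(C)C)(C(C)C)C(C)C)cc(O[Si](C(C)C)(C(C)C)C(C)C)c1)[C@H](c1ccc(O[Si](C(C)C)(C(C)C)C(C)C)cc1)O2)[C@@H](c1ccc(O[Si](C(C)C)(C(C)C)C(C)C)cc1)O4 | intermediate
21 | (S,E)‑4‑(BC‑unit)but‑3‑en‑2‑ol | C[C@H](O)/C=C/c3cc(O[Si](C(C)C)(C(C)C)C(C)C)cc4c3[C@H](c1cc(O[Si](C(C)C)(C(C)C)C(C)C)cc2c1[C@@H](c1cc(O[Si](C(C)C)(C(C)C)C(C)C)cc(O[Si](C(C)C)(C(C)C)C(C)C)c1)[C@H](c1ccc(O[Si](C(C)C)(C(C)C)C(C)C)cc1)O2)[C@@H](c1ccc(O[Si](C(C)C)(C(C)C)C(C)C)cc1)O4 | intermediate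
22 | (R,E)‑aryl allyl ether (ring A) | C[C@@H](Oc1cc(Br)cc(O[Si](C(C)C)(C(C)C)C(C)C)c1)/C=C/c3cc(O[Si](C(C)C)(C(C)C)C(C)C)cc4c3[C@H](c1cc(O[Si](C(C)C)(C(C)C)C(C)C)cc2c1[C@@H](c1cc(O[Si](C(C)C)(C(C)C)C(C)C)cc(O[Si](C(C)C)(C(C)C)C(C)C)c1)[C@H](c1ccc(O[Si](C(C)C)(C(C)C)C(C)C)cc1)O2)[C@@H](c1ccc(O[Si](C(C)C)(C(C)C)C(C)C)cc1)O4 | intermediate
23 | 3‑bromo‑2‑[(1R,2E)‑1‑(BC‑unit)but‑2‑enyl]‑5‑(TIPSO)phenol | Brc5cc(O[Si](C(C)C)(C(C)C)C(C)C)cc(O)c5[C@@H](c3cc(O[Si](C(C)C)(C(C)C)C(C)C)cc4c3[C@H](c1cc(O[Si](C(C)C)(C(C)C)C(C)C)cc2c1[C@@H](c1cc(O[Si](C(C)C)(C(C)C)C(C)C)cc(O[Si](C(C)C)(C(C)C)C(C)C)c1)[C@H](c1ccc(O[Si](C(C)C)(C(C)C)C(C)C)cc1)O2)[C@@H](c1ccc(O[Si](C(C)C)(C(C)C)C(C)C)cc1)O4)/C=C/C | intermediate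
24 | (3R)‑lactol, ring A | Brc5cc(O[Si](C(C)C)(C(C)C)C(C)C)cc6c5[C@@H](c3cc(O[Si](C(C)C)(C(C)C)C(C)C)cc4c3[C@H](c1cc(O[Si](C(C)C)(C(C)C)C(C)C)cc2c1[C@@H](c1cc(O[Si](C(C)C)(C(C)C)C(C)C)cc(O[Si](C(C)C)(C(C)C)C(C)C)c1)[C@H](c1ccc(O[Si](C(C)C)(C(C)C)C(C)C)cc1)O2)[C@@H](c1ccc(O[Si](C(C)C)(C(C)C)C(C)C)cc1)O4)C(O)O6 | intermediate
25 | A–B–C bromide (A: 2R,3R; B: 2S,3S; C: 2R,3R) | Brc5cc(O[Si](C(C)C)(C(C)C)C(C)C)cc6c5[C@@H](c3cc(O[Si](C(C)C)(C(C)C)C(C)C)cc4c3[C@H](c1cc(O[Si](C(C)C)(C(C)C)C(C)C)cc2c1[C@@H](c1cc(O[Si](C(C)C)(C(C)C)C(C)C)cc(O[Si](C(C)C)(C(C)C)C(C)C)c1)[C@H](c1ccc(O[Si](C(C)C)(C(C)C)C(C)C)cc1)O2)[C@@H](c1ccc(O[Si](C(C)C)(C(C)C)C(C)C)cc1)O4)[C@H](c1ccc(O[Si](C(C)C)(C(C)C)C(C)C)cc1)O6 | intermediate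
26 | tert‑butyldimethyl(4‑vinylphenoxy)silane | C=Cc1ccc(O[Si](C)(C)C(C)(C)C)cc1 | starting material
27 | nona‑silyl miyabenol A | CC(C)(C)[Si](C)(C)Oc7ccc(/C=C/c5cc(O[Si](C(C)C)(C(C)C)C(C)C)cc6c5[C@@H](c3cc(O[Si](C(C)C)(C(C)C)C(C)C)cc4c3[C@H](c1cc(O[Si](C(C)C)(C(C)C)C(C)C)cc2c1[C@@H](c1cc(O[Si](C(C)C)(C(C)C)C(C)C)cc(O[Si](C(C)C)(C(C)C)C(C)C)c1)[C@H](c1ccc(O[Si](C(C)C)(C(C)C)C(C)C)cc1)O2)[C@@H](c1ccc(O[Si](C(C)C)(C(C)C)C(C)C)cc1)O4)[C@H](c1ccc(O[Si](C(C)C)(C(C)C)C(C)C)cc1)O6)cc7 | intermediate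
28 | miyabenol A | Oc1ccc(/C=C/c2cc(O)cc3c2[C@@H](c2cc(O)cc4c2[C@H](c2cc(O)cc5c2[C@@H](c2cc(O)cc(O)c2)[C@H](c2ccc(O)cc2)O5)[C@@H](c2ccc(O)cc2)O4)[C@H](c2ccc(O)cc2)O3)cc1 | target

---

**Totals**

Total steps: 21. Longest linear sequence: 21 (from 5‑bromoresorcinol; phenol 3 and Grignard precursor 11 are reused in each cycle).

**Three steps most likely to fail**

1. **Aromatic Claisen rearrangements (steps 5, 11, 17; step 17 is the most hindered).** Risks are migration to the ortho carbon between the two oxygens, ionisation/[1,3] shift of the 1‑methyl‑3‑arylallyl ether, and incomplete chirality transfer through the CH3‑axial chair. Fallback: use C2‑symmetric 3,5‑dibromophenol as the aryl partner, so only one ortho product is possible. After ring closure, convert the unhindered C6–Br to the phenol by site‑selective Miyaura borylation/oxidation, leaving the flanked C4–Br as the handle.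

2. **One‑pot Grignard addition/acid cyclisation (steps 7, 13, 19).** Risks are enolisation of the α,α‑diaryl aldehyde, dehydration of the lactol to the achiral 3‑arylbenzofuran, and Friedel–Crafts capture of the benzylic cation by a neighbouring electron‑rich ring. Fallback: keep the ring closed and form the C2–aryl bond on the cyclic oxocarbenium instead. Convert the lactol to the 2‑phenylsulfonyl‑DHB (PhSO2H) and displace with 4‑TIPSOC6H4ZnBr/ZnBr2; attack anti to the C3 aryl gives the trans product under non‑basic conditions.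

3. **Mitsunobu etherification of the aryl‑conjugated secondary allylic alcohols (steps 4, 10, 16).** Risks are SN2′ attack or ion‑pair leakage that erodes the ee of the ether, and hence of C3. Fallback: set the C–O stereocentre on a non‑allylic substrate. Do the Mitsunobu of 3 with ethyl (S)‑ or (R)‑lactate, reduce with DIBAL to the α‑aryloxy aldehyde, then build the E‑alkene by Julia–Kocienski olefination with the benzylic PT‑sulfone of the growing fragment (its C4–Br converted to CH2SO2PT instead of the butenol).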